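The ratio of G charged to E and Q together in the flask is 1.25, so with the catalytic step by itself the stoichiometry allows c = 100%.

| setting | spring | midnight | noon | flask |
|---|---|---|---|---|
| E | 0.050 M | 0.050 M | 0.025 M | 0.050 M |
| Q | 0.050 M | 0.050 M | 0.025 M | 0.050 M |
| G | 0.125 M (fed, over 1.0 min) | 0.125 M (fed, over 1.0 min) | 0.125 M (fed, over 1.0 min) | 0.125 M (fed, over 1.0 min) |
| J | 70 µM | 110 µM | 50 µM | 50 µM |
| remark | run made earlier; the fed solution adds 0.50 times the starting volume | run made earlier; the fed solution adds 0.50 times the starting volume | run made earlier; the fed solution adds 0.50 times the starting volume | the fed solution adds 0.50 times the starting volume |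
| time |  |  |  | 30 min |

| run | time / min | E / % | Q / % |
|---|---|---|---|
| spring | 5.00 | 17.8 | 24.1 |
| spring | 12.0 | 20.3 | 20.5 |
| spring | 25.0 | 20.8 | 19.6 |
| spring | 40.0 | 19.1 | 19.4 |
| midnight | 3.00 | 14.5 | 26.2 |
| midnight | 6.00 | 16.2 | 19.2 |
| midnight | 15.0 | 14.6 | 15.7 |
| midnight | 40.0 | 16.2 | 16.9 |
| noon | 3.00 | 22.1 | 32.1 |
| noon | 6.00 | 17.8 | 24.0 |
| noon | 15.0 | 17.8 | 17.8 |
| noon | 40.0 | 19.4 | 17.5 |

(scatter of a reading: 1 percentage point)

- part of the E and Q charged together that has reacted at 30 min
- excess of D over Ty in the product at 30 min
- excess of Q over E among what is left of the two at 30 min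

- J is single-handed; E and Q are mirror images of each other, charged as a racemate, each of them at the stated concentration
- charges are per starting volume, the dose included; the dosed solution carries all of it
- the numbers in the tables scatter by 1 percentage point (one standard deviation)
- an excess is the difference of the two amounts in percent of their sum
- an excess is below zero if the other one leads

The runs stop short of that. I average the last two readings of each run and count everything per starting volume, since the feed dilutes all species alike.

Left of E and Q: spring 39.5%, midnight 31.7%, noon 36.3%

Share of charged G found in product: spring 48.4%, midnight 54.6%, noon 25.5%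

So I add a second process: a loss of G that needs no J, competing with a catalytic step that runs as [J]([E]+[Q]). The share of G in product is then S/(S + A), where S is the mean of [E]+[Q] between start and end, and A goes as 1/[J]. Each run gives A = S(1/share − 1), which I scale to the [J] of the flask:

spring 0.104 M, midnight 0.120 M, noon 0.0995 M

Their mean is 0.108 M, a value read from scattered readings. This A is the break-even concentration at the [J] charged to the flask: the level of E and Q together, counted per starting volume, at which G splits evenly between product and loss. Now c = (G charged / E and Q charged) × S/(S + A), and c sits inside S, so I iterate: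

S at its charge: c = 60.1%

S from that c: c = 49.2%

S from that c: c = 51.4%

The third process, E and Q passing into each other, adds no term here, since I pool them. It shows in the midnight run, where Q minus E shrinks from 12 percentage points to 0.7 points, so I expect eS near zero. I commit to c of about 51.4%; A does not reckon eP.

The forecast gives c = 41%, eP = 52% and eS = 0%, reading that “the catalyst dies”. My c stands higher.

The flask gives c = 54.5%, eP = 32.9% and eS = 0.0117%.

    G + J + E → J + D (k = 3800 L² mol⁻² s⁻¹)
    G + J + Q → J + Ty (k = 1600 L² mol⁻² s⁻¹)
    E ⇌ Q (k = 0.00260 s⁻¹)
    2 J → Z (k = 20.0 L mol⁻¹ s⁻¹)
    G → X (k = 0.00450 s⁻¹)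

Put back into the same rule, the c of the flask gives A = 0.0942 M. In the flask G, the limiting reagent, stands at 0% of its charge at 30.0 min, less than the 46% of its charge still left of Q. The same run without the passing of G into X reaches c = 92.7% against 54.5%, so that loss is the main reason for the shortfall.

In the neighbour with 85.0 µM of J, A scales to 0.0635 M, and the rounds give 76.5%, 61.7% and 65.2%. The computed c there is 64.5%.

All runs come from a simulation on assumed constants; the scatter is artificial.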